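**Retrosynthetic overview**
1. Target 46 comes from methyl ester 44, which comes from E-alkene 43 by diimide reduction. Alkene 43 is cut at C7=C8 by cross metathesis into vinyl oxirane 21 (fragment A) and vinyl dioxane 42 (fragment B).
2. Fragment A: the vinyl group comes from a Wittig reaction on an epoxy aldehyde. That aldehyde traces back through Sharpless epoxidation of E-allylic alcohol 18, carboalumination/CH2O on alkyne 15, and Negishi coupling of enol triflate 7 with homopropargylzinc 13.
3. Fragment B: the vinyl group comes from glycol cleavage and Wittig, and the ester from ozonolysis of a crotyl vinyl group. The 1,2-dioxane comes from H2O2 through two invertive C–O bond formations, first at the tertiary epoxide carbon C6 and then at the secondary mesylate C3.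
4. Acyclic precursor 37 comes from Sharpless epoxidation and Brown anti-crotylation of aldehyde 28, which comes from syn-carbocupration of methyl but-2-ynoate.
5. Ring order: the carbocycle is present from 1, the oxirane is closed in step 9, the dioxane is closed in step 19, and no ring is formed after the coupling.

Assumption: comments use natural-product numbering (C1 carboxyl, C3/C6 dioxane carbons, C9/C10 oxirane carbons). One-carbon reagents (MeI, Me3Al, CH2O, MePPh3Br, MeOH) are treated as reagents. Compound 1 is used as the racemate because its stereocentre is erased in step 3.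

**Fragment A**

Step 1
Reactants: 1 2-methylcyclohexanone (racemic)
Product: 3 2,6-dimethylcyclohexanone (cis/trans mixture), via kinetic lithium enolate 2 (not isolated)
Conditions: LiN(i-Pr)2 (1.05 equiv), THF, −78 °C; MeI, −78 to 0 °C
Reagents that add atoms: iodomethane, CI
Why: Kinetic enolate alkylation works here because the hindered amide removes the less hindered C6 proton at −78 °C and the enolate is methylated by SN2; the stereocentres formed are erased later.

Step 2
Reactants: 3 2,6-dimethylcyclohexanone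
Product: 5 2,2,6-trimethylcyclohexanone (racemic), via lithium enolate 4 (not isolated)
Conditions: LiN(i-Pr)2 (1.1 equiv), THF, 0 °C; MeI, DMPU, 0 °C to rt
Reagents that add atoms: iodomethane, CI
Why: Only one kind of α-hydrogen is left, so enolate alkylation can only give the gem-dimethyl ketone.

Step 3
Reactants: 5 2,2,6-trimethylcyclohexanone
Product: 7 2,6,6-trimethylcyclohex-1-en-1-yl trifluoromethanesulfonate, via lithium enolate 6 (not isolated)
Conditions: LiN(i-Pr)2 (1.1 equiv), THF, −78 to 0 °C; PhNTf2, 0 °C to rt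
Reagents that add atoms: N-phenylbis(trifluoromethanesulfonimide), O=S(=O)(N(c1ccccc1)S(=O)(=O)C(F)(F)F)C(F)(F)F
Why: Enol triflate formation by O-sulfonylation of the only possible enolate fixes the tetrasubstituted ring alkene and removes the last ring stereocentre.

Step 4
Reactants: 8 but-3-yn-1-ol
Product: 11 4-(trimethylsilyl)but-3-yn-1-ol, via dilithio alkynolate 9 (not isolated), via bis-silylated butynol 10 (not isolated)
Conditions: n-BuLi (2.1 equiv), THF, −78 °C; Me3SiCl (2.2 equiv), −78 °C to rt; then 1 M HCl, rt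
Reagents that add atoms: chlorotrimethylsilane, C[Si](C)(C)Cl
Why: Double deprotonation and silylation followed by selective acid hydrolysis of the labile O–Si bond leaves the alkyne C–H protected.

Step 5
Reactants: 11 4-(trimethylsilyl)but-3-yn-1-ol
Product: 12 (4-iodobut-1-yn-1-yl)trimethylsilane
Conditions: I2, PPh3, imidazole, CH2Cl2, 0 °C to rt
Reagents that add atoms: iodine, II
Why: Appel-type iodination (Garegg–Samuelsson conditions) converts the primary alcohol cleanly through its alkoxyphosphonium salt.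

Step 6
Reactants: 12 (4-iodobut-1-yn-1-yl)trimethylsilane; 7 2,6,6-trimethylcyclohex-1-en-1-yl trifluoromethanesulfonate
Product: 14 trimethyl[4-(2,6,6-trimethylcyclohex-1-en-1-yl)but-1-yn-1-yl]silane, via alkylzinc iodide 13 (not isolated)
Conditions: 12, Zn dust (activated with BrCH2CH2Br/Me3SiCl), LiCl, THF, 40 °C; then 7, Pd(dppf)Cl2 (5 mol %), THF/NMP, 60 °C
Reagents that add atoms: none
Why: Negishi sp3–sp2 coupling of a homopropargylzinc reagent with an alkenyl triflate is suitable because the wide-bite-angle dppf ligand favours reductive elimination over β-hydride elimination.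

Step 7
Reactants: 14 trimethyl[4-(2,6,6-trimethylcyclohex-1-en-1-yl)but-1-yn-1-yl]silane
Product: 15 2-(but-3-yn-1-yl)-1,3,3-trimethylcyclohex-1-ene
Conditions: K2CO3 (0.2 equiv), MeOH, rt
Reagents that add atoms: none
Why: Base-catalysed protodesilylation by methanolysis of the alkynyl C–Si bond frees the terminal alkyne without touching the ring alkene.

Step 8
Reactants: 15 2-(but-3-yn-1-yl)-1,3,3-trimethylcyclohex-1-ene
Product: 18 (2E)-3-methyl-5-(2,6,6-trimethylcyclohex-1-en-1-yl)pent-2-en-1-ol, via alkenylalane 16 (not isolated), via lithium alanate 17 (not isolated)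
Conditions: Me3Al (2 equiv), Cp2ZrCl2 (0.25 equiv), CH2Cl2, 0 °C to rt, evaporate excess Me3Al; n-BuLi (1 equiv), hexane/THF, −78 to 0 °C; (CH2O)n, rt; 1 M HCl, 0 °C
Reagents that add atoms: trimethylaluminium, C[Al](C)C; paraformaldehyde (reacts as formaldehyde), C=O
Why: Negishi zirconium-catalysed carboalumination adds Me–Al syn and terminally across the alkyne, and trapping the alanate with formaldehyde proceeds with retention, so the trisubstituted alkene is formed as the E isomer only.

Step 9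
Reactants: 18 (2E)-3-methyl-5-(2,6,6-trimethylcyclohex-1-en-1-yl)pent-2-en-1-ol
Product: 19 {(2S,3S)-3-methyl-3-[2-(2,6,6-trimethylcyclohex-1-en-1-yl)ethyl]oxiran-2-yl}methanol
Conditions: Ti(Oi-Pr)4 (5 mol %), L-(+)-diethyl tartrate (7 mol %), t-BuOOH (2 equiv, decane), 4 Å MS, CH2Cl2, −20 °C
Reagents that add atoms: tert-butyl hydroperoxide, CC(C)(C)OO
Why: Sharpless asymmetric epoxidation is hydroxyl-directed, so only the allylic alkene reacts, and L-(+)-tartrate delivers oxygen to the face of the E-allylic alcohol that sets both oxirane centres (C9, C10) as S,S, as with geraniol.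

Step 10
Reactants: 19 {(2S,3S)-3-methyl-3-[2-(2,6,6-trimethylcyclohex-1-en-1-yl)ethyl]oxiran-2-yl}methanol
Product: 20 (2R,3S)-3-methyl-3-[2-(2,6,6-trimethylcyclohex-1-en-1-yl)ethyl]oxirane-2-carbaldehyde
Conditions: TEMPO (10 mol %), PhI(OAc)2 (1.1 equiv), CH2Cl2, rt
Reagents that add atoms: none
Why: Oxoammonium (TEMPO/PhI(OAc)2) oxidation stops at the aldehyde and spares the oxirane and alkene; the geometry is unchanged and only the descriptor at C2 changes.

Step 11
Reactants: 20 (2R,3S)-3-methyl-3-[2-(2,6,6-trimethylcyclohex-1-en-1-yl)ethyl]oxirane-2-carbaldehyde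
Product: 21 (2S,3S)-3-ethenyl-2-methyl-2-[2-(2,6,6-trimethylcyclohex-1-en-1-yl)ethyl]oxirane (fragment A)
Conditions: MePPh3Br (1.3 equiv), KN(SiMe3)2 (1.25 equiv), THF, 0 °C; then 20, −78 to 0 °C
Reagents that add atoms: methyltriphenylphosphonium bromide, C[P+](c1ccccc1)(c1ccccc1)c1ccccc1.[Br-]
Why: Wittig methylenation of the epoxy aldehyde at low temperature is faster than any epimerisation, so the oxirane centres are carried over intact.

**Fragment B**

Step 12
Reactants: 22 2-(2-bromoethyl)-1,3-dioxolane; 23 methyl but-2-ynoate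
Product: 27 methyl (2E)-5-(1,3-dioxolan-2-yl)-3-methylpent-2-enoate, via Grignard reagent 24 (not isolated), via alkylcopper 25 (not isolated), via alkenylcopper 26 (not isolated)
Conditions: 22, Mg turnings, THF, ≤30 °C; CuBr·SMe2 (1 equiv), −78 °C; 23, −78 °C; aq. NH4Cl quench at −78 °C
Reagents that add atoms: none
Why: Syn-carbocupration (conjugate addition) of the ynoate, with a cold protonation before the alkenylcopper can isomerise, places the new chain trans to the ester and gives the E-enoate.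

Step 13
Reactants: 27 methyl (2E)-5-(1,3-dioxolan-2-yl)-3-methylpent-2-enoate
Product: 28 methyl (2E)-3-methyl-6-oxohex-2-enoate
Conditions: 2 M HCl, THF, rt
Reagents that add atoms: water, O
Why: Acid-catalysed acetal hydrolysis frees the aldehyde while the β,β-disubstituted enoate is inert.

Step 14
Reactants: 28 methyl (2E)-3-methyl-6-oxohex-2-enoate; 29 (E)-but-2-ene
Product: 34 methyl (2E,6R,7S)-6-hydroxy-3,7-dimethylnona-2,8-dienoate, via (E)-crotylpotassium 30 (not isolated), via borate complex 31 (not isolated), via (E)-crotylborane 32 (not isolated), via borinic ester 33 (not isolated)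
Conditions: 29, n-BuLi, KOt-Bu, THF, −78 to −45 °C; (−)-Ipc2BOMe, −78 °C; BF3·OEt2, −78 °C; 28, −78 °C; then 3 M NaOH, 30 % H2O2, 0 °C to rt
Reagents that add atoms: none
Why: Brown asymmetric crotylboration runs through a closed Zimmerman–Traxler chair, in which the E-crotyl geometry gives the anti C2/C3 relationship and the (−)-Ipc2B group (from (+)-α-pinene) selects the aldehyde face that gives the R carbinol, while the enoate does not react at −78 °C.

Step 15
Reactants: 34 methyl (2E,6R,7S)-6-hydroxy-3,7-dimethylnona-2,8-dienoate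
Product: 35 methyl (2E,6R,7S)-6-(methanesulfonyloxy)-3,7-dimethylnona-2,8-dienoate
Conditions: MsCl, Et3N, CH2Cl2, 0 °C
Reagents that add atoms: methanesulfonyl chloride, CS(=O)(=O)Cl
Why: Mesylation activates the C3 oxygen with retention, and having no carbonyl next to C2 excludes E1cB loss of the leaving group later.

Step 16
Reactants: 35 methyl (2E,6R,7S)-6-(methanesulfonyloxy)-3,7-dimethylnona-2,8-dienoate
Product: 36 (3S,4R,7E)-9-hydroxy-3,7-dimethylnona-1,7-dien-4-yl methanesulfonate
Conditions: i-Bu2AlH (2.3 equiv), CH2Cl2, −78 °C; aq. KNaC4H4O6 (potassium sodium tartrate)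
Reagents that add atoms: none
Why: 1,2-Reduction of the enoate with i-Bu2AlH gives the E-allylic alcohol, and a secondary mesylate is not displaced by this hydride at −78 °C.

Step 17
Reactants: 36 (3S,4R,7E)-9-hydroxy-3,7-dimethylnona-1,7-dien-4-yl methanesulfonate
Product: 37 (3S,4R)-6-[(2R,3R)-3-(hydroxymethyl)-2-methyloxiran-2-yl]-3-methylhex-1-en-4-yl methanesulfonate
Conditions: Ti(Oi-Pr)4 (10 mol %), D-(−)-diethyl tartrate (12 mol %), t-BuOOH (2 equiv, decane), 4 Å MS, CH2Cl2, −20 °C
Reagents that add atoms: tert-butyl hydroperoxide, CC(C)(C)OO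
Why: Sharpless asymmetric epoxidation under reagent control with D-(−)-tartrate gives the (2R,3R)-epoxy alcohol, which places C6 in the configuration opposite to the one needed before an invertive opening, and the isolated vinyl group is untouched.

Step 18
Reactants: 37 (3S,4R)-6-[(2R,3R)-3-(hydroxymethyl)-2-methyloxiran-2-yl]-3-methylhex-1-en-4-yl methanesulfonate
Product: 38 (3S,4R,7S,8R)-7-hydroperoxy-8,9-dihydroxy-3,7-dimethylnon-1-en-4-yl methanesulfonate
Conditions: anhydrous H2O2 in Et2O (10 equiv), H3PMo12O40 (phosphomolybdic acid, 3 mol %), Et2O, rt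
Reagents that add atoms: hydrogen peroxide, OO
Why: Acid-catalysed perhydrolysis of the epoxide opens the tertiary, better cation-stabilising carbon in a borderline SN2 process with backside attack, so C6 is inverted from R to S and receives the O–O unit while C7 keeps its oxygen.

Step 19
Reactants: 38 (3S,4R,7S,8R)-7-hydroperoxy-8,9-dihydroxy-3,7-dimethylnon-1-en-4-yl methanesulfonate
Product: 39 (1R)-1-{(3S,6S)-6-[(2S)-but-3-en-2-yl]-3-methyl-1,2-dioxan-3-yl}ethane-1,2-diol
Conditions: KOt-Bu (1.1 equiv), 18-crown-6 (1.1 equiv), THF (0.02 M), 0 °C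
Reagents that add atoms: none
Why: One equivalent of base deprotonates only the hydroperoxide, and the weakly basic but strongly nucleophilic peroxide anion displaces the mesylate in a 6-exo-tet intramolecular SN2 reaction with inversion at C3 (R to S), closing a chair dioxane with both large groups equatorial.

Step 20
Reactants: 39 (1R)-1-{(3S,6S)-6-[(2S)-but-3-en-2-yl]-3-methyl-1,2-dioxan-3-yl}ethane-1,2-diol
Product: 40 methyl (2R)-2-{(3S,6S)-6-[(1R)-1,2-dihydroxyethyl]-6-methyl-1,2-dioxan-3-yl}propanoate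
Conditions: O3, 2.5 M NaOH in MeOH (5 equiv), CH2Cl2, −78 °C; cold pH 7 phosphate buffer
Reagents that add atoms: ozone, [O-][O+]=O; methanol, CO
Why: Marshall ozonolysis in methanolic NaOH cleaves the only alkene, and ozone oxidises the aldehyde hemiacetal anion directly to the methyl ester at −78 °C, which is too cold for C2 epimerisation or β-elimination of the peroxide.

Step 21
Reactants: 40 methyl (2R)-2-{(3S,6S)-6-[(1R)-1,2-dihydroxyethyl]-6-methyl-1,2-dioxan-3-yl}propanoate
Product: 41 methyl (2R)-2-[(3S,6S)-6-formyl-6-methyl-1,2-dioxan-3-yl]propanoate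
Conditions: NaIO4 (1.5 equiv), THF/H2O, 0 °C to rt
Reagents that add atoms: none
Why: Malaprade glycol cleavage removes C8 under neutral oxidative conditions that a dialkyl peroxide tolerates, and the aldehyde formed cannot enolise.

Step 22
Reactants: 41 methyl (2R)-2-[(3S,6S)-6-formyl-6-methyl-1,2-dioxan-3-yl]propanoate
Product: 42 methyl (2R)-2-[(3S,6S)-6-ethenyl-6-methyl-1,2-dioxan-3-yl]propanoate (fragment B)
Conditions: MePPh3Br (1.2 equiv), KN(SiMe3)2 (1.1 equiv), THF, 0 °C; then 41, −78 to 0 °C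
Reagents that add atoms: methyltriphenylphosphonium bromide, C[P+](c1ccccc1)(c1ccccc1)c1ccccc1.[Br-]
Why: In this Wittig methylenation, addition of the ylide to the aldehyde at −78 °C is much faster than deprotonation of the ester α-position, so the ester, the O–O bond and C2 survive.

**Coupling and endgame**

Step 23
Reactants: 21 (2S,3S)-3-ethenyl-2-methyl-2-[2-(2,6,6-trimethylcyclohex-1-en-1-yl)ethyl]oxirane; 42 methyl (2R)-2-[(3S,6S)-6-ethenyl-6-methyl-1,2-dioxan-3-yl]propanoate
Product: 43 methyl (2R)-2-{(3S,6S)-6-methyl-6-[(E)-2-{(2S,3S)-3-methyl-3-[2-(2,6,6-trimethylcyclohex-1-en-1-yl)ethyl]oxiran-2-yl}ethenyl]-1,2-dioxan-3-yl}propanoate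
Conditions: 21 (2 equiv), 42 (1 equiv), second-generation Hoveyda–Grubbs catalyst (10 mol % in two portions), CH2Cl2 (0.2 M), 40 °C, argon sparge
Reagents that add atoms: none
Why: Olefin cross metathesis between a slowly homodimerising vinyl oxirane and a non-homodimerising vinyl group on a fully substituted allylic carbon is selective for the cross product, and the ruthenium carbene tolerates dialkyl peroxides, oxiranes and the inert tetrasubstituted alkene.

Step 24
Reactants: 43 methyl (2R)-2-{(3S,6S)-6-methyl-6-[(E)-2-{(2S,3S)-3-methyl-3-[2-(2,6,6-trimethylcyclohex-1-en-1-yl)ethyl]oxiran-2-yl}ethenyl]-1,2-dioxan-3-yl}propanoate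
Product: 44 methyl (2R)-2-{(3S,6R)-6-methyl-6-[2-{(2S,3S)-3-methyl-3-[2-(2,6,6-trimethylcyclohex-1-en-1-yl)ethyl]oxiran-2-yl}ethyl]-1,2-dioxan-3-yl}propanoate
Conditions: 2-nitrobenzenesulfonyl hydrazide (10–20 equiv in portions), Et3N, CH2Cl2, rt
Reagents that add atoms: none
Why: Diimide reduction transfers H2 in a concerted way to the disubstituted alkene only, leaving the O–O bond, the oxirane and the tetrasubstituted alkene intact; C6 keeps its geometry and only its descriptor changes to R.

Step 25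
Reactants: 44 methyl (2R)-2-{(3S,6R)-6-methyl-6-[2-{(2S,3S)-3-methyl-3-[2-(2,6,6-trimethylcyclohex-1-en-1-yl)ethyl]oxiran-2-yl}ethyl]-1,2-dioxan-3-yl}propanoate
Product: 46 (2R)-2-{(3S,6R)-6-methyl-6-[2-{(2S,3S)-3-methyl-3-[2-(2,6,6-trimethylcyclohex-1-en-1-yl)ethyl]oxiran-2-yl}ethyl]-1,2-dioxan-3-yl}propanoic acid (CNP0204283.1), via lithium carboxylate 45 (not isolated)
Conditions: LiOH (5 equiv), THF/MeOH/H2O (3:1:1), 0 °C to rt; then cold 0.5 M HCl to pH 5
Reagents that add atoms: lithium hydroxide, [Li+].[OH-]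
Why: Saponification by acyl–oxygen cleavage at or below room temperature leaves the oxirane and dialkyl peroxide untouched and is mild enough to avoid retro-oxa-Michael epimerisation, and acidifying only to pH 5 protects the oxirane.

**Compound list**
1 | 2-methylcyclohexanone (racemic) | CC1CCCCC1=O | starting material
2 | lithium 6-methylcyclohex-1-en-1-olate | [Li]OC1=CCCCC1C | intermediate
3 | 2,6-dimethylcyclohexanone (cis/trans) | CC1CCCC(C)C1=O | intermediate
4 | lithium 2,6-dimethylcyclohex-1-en-1-olate | [Li]OC1=C(C)CCCC1C | intermediate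
5 | 2,2,6-trimethylcyclohexanone (racemic) | CC1CCCC(C)(C)C1=O | intermediate
6 | lithium 2,6,6-trimethylcyclohex-1-en-1-olate | [Li]OC1=C(C)CCCC1(C)C | intermediate
7 | 2,6,6-trimethylcyclohex-1-en-1-yl trifluoromethanesulfonate | CC1=C(OS(=O)(=O)C(F)(F)F)C(C)(C)CCC1 | intermediate
8 | but-3-yn-1-ol | C#CCCO | starting material
9 | dilithium salt of but-3-yn-1-ol | [Li]C#CCCO[Li] | intermediate
10 | trimethyl{4-[(trimethylsilyl)oxy]but-1-yn-1-yl}silane | C[Si](C)(C)C#CCCO[Si](C)(C)C | intermediate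
11 | 4-(trimethylsilyl)but-3-yn-1-ol | C[Si](C)(C)C#CCCO | intermediate
12 | (4-iodobut-1-yn-1-yl)trimethylsilane | C[Si](C)(C)C#CCCI | intermediate
13 | [4-(trimethylsilyl)but-3-yn-1-yl]zinc iodide | C[Si](C)(C)C#CCC[Zn]I | intermediate
14 | trimethyl[4-(2,6,6-trimethylcyclohex-1-en-1-yl)but-1-yn-1-yl]silane | CC1=C(CCC#C[Si](C)(C)C)C(C)(C)CCC1 | intermediate
15 | 2-(but-3-yn-1-yl)-1,3,3-trimethylcyclohex-1-ene | CC1=C(CCC#C)C(C)(C)CCC1 | intermediate
16 | dimethyl[(1E)-2-methyl-4-(2,6,6-trimethylcyclohex-1-en-1-yl)but-1-en-1-yl]alane | CC1=C(CC/C(C)=C/[Al](C)C)C(C)(C)CCC1 | intermediate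
17 | lithium butyl(dimethyl)[(1E)-2-methyl-4-(2,6,6-trimethylcyclohex-1-en-1-yl)but-1-en-1-yl]alanate | [Li+].CC1=C(CC/C(C)=C/[Al-](C)(C)CCCC)C(C)(C)CCC1 | intermediate
18 | (2E)-3-methyl-5-(2,6,6-trimethylcyclohex-1-en-1-yl)pent-2-en-1-ol | CC1=C(CC/C(C)=C/CO)C(C)(C)CCC1 | intermediate
19 | {(2S,3S)-3-methyl-3-[2-(2,6,6-trimethylcyclohex-1-en-1-yl)ethyl]oxiran-2-yl}methanol | CC1=C(CC[C@]2(C)O[C@H]2CO)C(C)(C)CCC1 | intermediate
20 | (2R,3S)-3-methyl-3-[2-(2,6,6-trimethylcyclohex-1-en-1-yl)ethyl]oxirane-2-carbaldehyde | CC1=C(CC[C@]2(C)O[C@H]2C=O)C(C)(C)CCC1 | intermediate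
21 | (2S,3S)-3-ethenyl-2-methyl-2-[2-(2,6,6-trimethylcyclohex-1-en-1-yl)ethyl]oxirane | CC1=C(CC[C@]2(C)O[C@H]2C=C)C(C)(C)CCC1 | intermediate
22 | 2-(2-bromoethyl)-1,3-dioxolane | BrCCC1OCCO1 | starting material
23 | methyl but-2-ynoate | CC#CC(=O)OC | starting material
24 | [2-(1,3-dioxolan-2-yl)ethyl]magnesium bromide | Br[Mg]CCC1OCCO1 | intermediate
25 | [2-(1,3-dioxolan-2-yl)ethyl]copper | [Cu]CCC1OCCO1 | intermediate
26 | α-cuprio enoate (Cu cis to the new chain) | COC(=O)/C([Cu])=C(\C)CCC1OCCO1 | intermediate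
27 | methyl (2E)-5-(1,3-dioxolan-2-yl)-3-methylpent-2-enoate | COC(=O)/C=C(\C)CCC1OCCO1 | intermediate
28 | methyl (2E)-3-methyl-6-oxohex-2-enoate | COC(=O)/C=C(\C)CCC=O | intermediate
29 | (E)-but-2-ene | C/C=C/C | starting material
30 | (E)-crotylpotassium | C/C=C/C[K] | intermediate
31 | potassium (E)-crotyl(methoxy)bis(isopinocampheyl)borate | [K+].C/C=C/C[B-](OC)([C@@H]1C[C@@H]2C[C@H]([C@H]1C)C2(C)C)[C@@H]1C[C@@H]2C[C@H]([C@H]1C)C2(C)C | intermediate
32 | (E)-crotylbis(isopinocampheyl)borane, (−)-Ipc series | C/C=C/CB([C@@H]1C[C@@H]2C[C@H]([C@H]1C)C2(C)C)[C@@H]1C[C@@H]2C[C@H]([C@H]1C)C2(C)C | intermediate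
33 | bis(isopinocampheyl)borinic ester of 34 | COC(=O)/C=C(\C)CC[C@@H](OB([C@@H]1C[C@@H]2C[C@H]([C@H]1C)C2(C)C)[C@@H]1C[C@@H]2C[C@H]([C@H]1C)C2(C)C)[C@@H](C)C=C | intermediate
34 | methyl (2E,6R,7S)-6-hydroxy-3,7-dimethylnona-2,8-dienoate | COC(=O)/C=C(\C)CC[C@@H](O)[C@@H](C)C=C | intermediate
35 | methyl (2E,6R,7S)-6-(methanesulfonyloxy)-3,7-dimethylnona-2,8-dienoate | COC(=O)/C=C(\C)CC[C@@H](OS(C)(=O)=O)[C@@H](C)C=C | intermediate
36 | (3S,4R,7E)-9-hydroxy-3,7-dimethylnona-1,7-dien-4-yl methanesulfonate | OC/C=C(\C)CC[C@@H](OS(C)(=O)=O)[C@@H](C)C=C | intermediate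
37 | (3S,4R)-6-[(2R,3R)-3-(hydroxymethyl)-2-methyloxiran-2-yl]-3-methylhex-1-en-4-yl methanesulfonate | OC[C@H]1O[C@]1(C)CC[C@@H](OS(C)(=O)=O)[C@@H](C)C=C | intermediate
38 | (3S,4R,7S,8R)-7-hydroperoxy-8,9-dihydroxy-3,7-dimethylnon-1-en-4-yl methanesulfonate | OC[C@@H](O)[C@@](C)(OO)CC[C@@H](OS(C)(=O)=O)[C@@H](C)C=C | intermediate
39 | (1R)-1-{(3S,6S)-6-[(2S)-but-3-en-2-yl]-3-methyl-1,2-dioxan-3-yl}ethane-1,2-diol | OC[C@@H](O)[C@]1(C)CC[C@@H]([C@@H](C)C=C)OO1 | intermediate
40 | methyl (2R)-2-{(3S,6S)-6-[(1R)-1,2-dihydroxyethyl]-6-methyl-1,2-dioxan-3-yl}propanoate | OC[C@@H](O)[C@]1(C)CC[C@@H]([C@@H](C)C(=O)OC)OO1 | intermediate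
41 | methyl (2R)-2-[(3S,6S)-6-formyl-6-methyl-1,2-dioxan-3-yl]propanoate | O=C[C@]1(C)CC[C@@H]([C@@H](C)C(=O)OC)OO1 | intermediate
42 | methyl (2R)-2-[(3S,6S)-6-ethenyl-6-methyl-1,2-dioxan-3-yl]propanoate | C=C[C@]1(C)CC[C@@H]([C@@H](C)C(=O)OC)OO1 | intermediate
43 | cross-metathesis product, (7E)-alkene methyl ester | CC1=C(CC[C@]2(C)O[C@H]2/C=C/[C@]2(C)CC[C@@H]([C@@H](C)C(=O)OC)OO2)C(C)(C)CCC1 | intermediate
44 | methyl ester of the target (2R,3S,6R; oxirane S,S) | CC1=C(CC[C@]2(C)O[C@H]2CC[C@]2(C)CC[C@@H]([C@@H](C)C(=O)OC)OO2)C(C)(C)CCC1 | intermediate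
45 | lithium salt of the target | [Li+].CC1=C(CC[C@]2(C)O[C@H]2CC[C@]2(C)CC[C@@H]([C@@H](C)C(=O)[O-])OO2)C(C)(C)CCC1 | intermediate
46 | CNP0204283.1 | CC1=C(CC[C@]2(C)O[C@H]2CC[C@]2(C)CC[C@@H]([C@@H](C)C(=O)O)OO2)C(C)(C)CCC1 | target

**Counts**
- Total step count: 25.
- Longest linear sequence: 14 steps (steps 12–25).
- The fragment A line from 1 is 12 steps to the target.
- The side branch from 8 is 11 steps to the target.

**Steps most likely to fail**

Step 23 (cross metathesis). Both alkenes are slow: one sits on a fully substituted peroxy carbon and the other on an oxirane. Dimerisation of 21 or catalyst death may therefore win.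
- The fallback sets out from 15 and 42 and comes back at 44.
- Alkyne 15 is carboaluminated as in step 8 to alkenylalane 16, which is quenched with I2 to give 2-[(3E)-4-iodo-3-methylbut-3-en-1-yl]-1,3,3-trimethylcyclohex-1-ene F6.
- The vinyl group of 42 is hydroborated with 9-BBN-H (THF, 0 °C to rt) to give methyl (2R)-2-{(3S,6R)-6-[2-(9-borabicyclo[3.3.1]nonan-9-yl)ethyl]-6-methyl-1,2-dioxan-3-yl}propanoate F7.
- B-alkyl Suzuki–Miyaura coupling of the two (Pd(dppf)Cl2, AsPh3, Cs2CO3, DMF/THF/H2O, rt) gives methyl (2R)-2-{(3S,6R)-6-methyl-6-[(3E)-4-methyl-6-(2,6,6-trimethylcyclohex-1-en-1-yl)hex-3-en-1-yl]-1,2-dioxan-3-yl}propanoate F8.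
- Shi epoxidation with the L-fructose-derived ketone follows (KHSO5 as 2KHSO5·KHSO4·K2SO4, K2CO3 buffer pH 10.5, MeCN/dimethoxymethane, 0 °C). The reagent reaches the E-trisubstituted alkene faster than the shielded ring alkene and gives the S,S oxirane, that is 44.

Step 18 (perhydrolysis). Three problems can lower yield or fidelity: partial ionisation at C6 would erode the configuration, traces of water give the triol, and the β-hydroxy hydroperoxide can fragment in step 19.
- The fallback sets out from 37 and comes back at 39, and it reverses the order of the two C–O bond formations.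
- The C3 mesylate is displaced with inversion by 2-methoxypropan-2-yl hydroperoxide (CsOH·H2O, DMF, 0 °C) to give {(2R,3R)-3-[(3S,4S)-3-[(2-methoxypropan-2-yl)peroxy]-4-methylhex-5-en-1-yl]-3-methyloxiran-2-yl}methanol F4.
- Aqueous AcOH/THF unmasks {(2R,3R)-3-[(3S,4S)-3-hydroperoxy-4-methylhex-5-en-1-yl]-3-methyloxiran-2-yl}methanol F5.
- Catalytic camphorsulfonic acid in CH2Cl2 then drives the intramolecular 6-exo opening of the oxirane at the tertiary carbon with inversion, giving 39.

Step 6 (Negishi coupling at the hindered tetrasubstituted triflate). Slow transmetalation and β-hydride elimination may dominate.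
- The fallback sets out from 7 and comes back at 14, and it moves the C–C bond formation away from the ring carbon.
- Methoxycarbonylation (Pd(OAc)2, PPh3, CO 1 atm, MeOH, Et3N, DMF, 60 °C) gives methyl 2,6,6-trimethylcyclohex-1-ene-1-carboxylate F1.
- Reduction with i-Bu2AlH gives (2,6,6-trimethylcyclohex-1-en-1-yl)methanol F2.
- PBr3 (Et2O, 0 °C) gives 2-(bromomethyl)-1,3,3-trimethylcyclohex-1-ene F3.
- SN2 alkylation of lithiated 1-(trimethylsilyl)propyne (n-BuLi, THF, −78 °C) with this bromide gives 14.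

**Further compounds**
F1 | step 6 | methyl 2,6,6-trimethylcyclohex-1-ene-1-carboxylate | COC(=O)C1=C(C)CCCC1(C)C
F2 | step 6 | (2,6,6-trimethylcyclohex-1-en-1-yl)methanol | OCC1=C(C)CCCC1(C)C
F3 | step 6 | 2-(bromomethyl)-1,3,3-trimethylcyclohex-1-ene | BrCC1=C(C)CCCC1(C)C
F4 | step 18 | {(2R,3R)-3-[(3S,4S)-3-[(2-methoxypropan-2-yl)peroxy]-4-methylhex-5-en-1-yl]-3-methyloxiran-2-yl}methanol | OC[C@H]1O[C@]1(C)CC[C@H](OOC(C)(C)OC)[C@@H](C)C=C
F5 | step 18 | {(2R,3R)-3-[(3S,4S)-3-hydroperoxy-4-methylhex-5-en-1-yl]-3-methyloxiran-2-yl}methanol | OC[C@H]1O[C@]1(C)CC[C@H](OO)[C@@H](C)C=C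
F6 | step 23 | 2-[(3E)-4-iodo-3-methylbut-3-en-1-yl]-1,3,3-trimethylcyclohex-1-ene | CC1=C(CC/C(C)=C/I)C(C)(C)CCC1
F7 | step 23 | methyl (2R)-2-{(3S,6R)-6-[2-(9-borabicyclo[3.3.1]nonan-9-yl)ethyl]-6-methyl-1,2-dioxan-3-yl}propanoate | C1CC2CCCC(C1)B2CC[C@]1(C)CC[C@@H]([C@@H](C)C(=O)OC)OO1
F8 | step 23 | methyl (2R)-2-{(3S,6R)-6-methyl-6-[(3E)-4-methyl-6-(2,6,6-trimethylcyclohex-1-en-1-yl)hex-3-en-1-yl]-1,2-dioxan-3-yl}propanoate | CC1=C(CC/C(C)=C/CC[C@]2(C)CC[C@@H]([C@@H](C)C(=O)OC)OO2)C(C)(C)CCC1
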